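**Plan**

1. Numbering: butenolide O1, C2–C5; side chain C1' (carbinol) to C17'. Cuts: lactone O1–C2 and C3=C4 (lactonisation/Wittig on a dioxanone), C1'–C2' (azaenolate allylation), C4'–C5' (Negishi coupling), C10'–C11' (radical decarboxylative alkenylation), C9'–C10' ([3,3] shift) and C12'–CH3 (alkyne methylalumination).
2. Enabling feature: the open-chain 1,5-diene C7'=C8'(CH3)–C9'H2–C10'H2–C11'H=C12'(CH3); no ring is involved. C10' is the α-carbon of a would-be 4-methylalk-4-enoic acid, so a Johnson–Claisen carboxyl on C10' serves as a traceless radical precursor. C11' is the hydrogen-bearing end of a methyl-branched alkene, i.e. the metal-bearing carbon of a methylaluminated terminal alkyne.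
3. Forward order: a C9 alkenyl iodide (2 steps) and a C8 redox-active ester (4 steps) are joined at C10'–C11' to give the C16 chain. The chain is converted to its iodide and joined at C4'–C5' to an iodoalkene–dioxane head piece that already carries C1'. The only ring of the target, the butenolide, arises last by deprotection and lactonisation.
4. Stereochemistry: C1' (R) from RAMP-hydrazone alkylation of 2,2-dimethyl-1,3-dioxan-5-one; E C11'=C12' from syn-carboalumination; E C7'=C8' from the chair Johnson–Claisen shift; C3'=C4' from hydroxyl-directed trans-hydroalumination/iodination followed by stereoretentive coupling.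

Key step: step 7

Assumption: the RAMP azaenolate of the dioxanone is taken to be alkylated with the facial sense usual for SAMP/RAMP ketone hydrazones (RAMP giving 4R); compounds 1, 5, 17, 21 and 22 are taken as commercial.

**Route**

Step 1
Reactants: 1 5-bromo-2-methylpent-2-ene
Product: 2 6-methylhept-5-en-1-yne
Conditions: lithium acetylide–ethylenediamine complex (1.3 equiv), DMSO, 10 °C → rt
Reagents that add atoms: lithium acetylide–ethylenediamine complex, [Li]C#C.NCCN
Why: SN2 displacement of the primary homoallylic bromide by acetylide in DMSO is a standard terminal-alkyne synthesis (acetylide alkylation), with E2 loss of HBr as the only competing path.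

Step 2
Reactants: 2 6-methylhept-5-en-1-yne
Product: 4 (1E)-1-iodo-2,6-dimethylhepta-1,5-diene, via alkenyldimethylalane 3 (not isolated)
Conditions: Al(CH3)3 (2 equiv), (C5H5)2ZrCl2 (0.25 equiv), CH2Cl2, 0 °C → rt; then I2, THF, −30 → 0 °C
Reagents that add atoms: trimethylaluminium, C[Al](C)C; iodine, II
Why: Zirconium-catalysed carboalumination (methylalumination) adds CH3 to C12' and aluminium to C11' in a syn fashion with the metal at the terminal carbon, and iodinolysis of the C–Al bond with retention should give the E iodide while the trisubstituted alkene stays untouched.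

Step 3
Reactants: 5 3-(tert-butyldimethylsilyloxy)propanal
Product: 6 5-(tert-butyldimethylsilyloxy)-2-methylpent-1-en-3-ol (racemic)
Conditions: isopropenylmagnesium bromide (1.2 equiv), THF, −78 → 0 °C; H2O work-up
Reagents that add atoms: isopropenylmagnesium bromide, CC(=C)[Mg]Br
Why: 1,2-Addition of an alkenyl Grignard reagent to the aldehyde builds the 2-methylallylic alcohol; the carbinol centre is left racemic because step 4 destroys it.

Step 4
Reactants: 6 5-(tert-butyldimethylsilyloxy)-2-methylpent-1-en-3-ol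
Product: 9 ethyl (4E)-7-(tert-butyldimethylsilyloxy)-4-methylhept-4-enoate, via mixed orthoester 7 (not isolated), via ketene acetal 8 (not isolated)
Conditions: CH3C(OEt)3 (6 equiv), EtCO2H (0.1 equiv), 140 °C, EtOH distilled off
Reagents that add atoms: triethyl orthoacetate, CC(OCC)(OCC)OCC
Why: Johnson–Claisen rearrangement: the [3,3] shift of ketene acetal 8 through a chair with the CH2CH2OTBS group equatorial (the axial arrangement clashes with the ethoxy group) forms C9'–C10' and should give the E C7'=C8' alkene with the ester carbon on C10'.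

Step 5
Reactants: 9 ethyl (4E)-7-(tert-butyldimethylsilyloxy)-4-methylhept-4-enoate
Product: 10 (4E)-7-(tert-butyldimethylsilyloxy)-4-methylhept-4-enoic acid
Conditions: LiOH, THF/MeOH/H2O, rt; then 1 M HCl to pH 4, 0 °C
Reagents that add atoms: lithium hydroxide, [Li+].[OH-]
Why: Saponification of the ethyl ester with hydroxide, to which silyl ether and alkene are inert, followed by brief mild acidification.

Step 6
Reactants: 10 (4E)-7-(tert-butyldimethylsilyloxy)-4-methylhept-4-enoic acid
Product: 11 1,3-dioxoisoindolin-2-yl (4E)-7-(tert-butyldimethylsilyloxy)-4-methylhept-4-enoate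
Conditions: N-hydroxyphthalimide (1.1 equiv), N,N'-diisopropylcarbodiimide (1.1 equiv), DMAP (0.1 equiv), CH2Cl2, rt
Reagents that add atoms: N-hydroxyphthalimide, O=C1c2ccccc2C(=O)N1O
Why: Carbodiimide-mediated (Steglich-type) esterification with N-hydroxyphthalimide turns the carboxyl into a redox-active ester that can accept one electron and lose CO2.

Step 7
Reactants: 4 (1E)-1-iodo-2,6-dimethylhepta-1,5-diene; 11 1,3-dioxoisoindolin-2-yl (4E)-7-(tert-butyldimethylsilyloxy)-4-methylhept-4-enoate
Product: 14 tert-butyldimethyl{[(3E,7E)-4,8,12-trimethyltrideca-3,7,11-trien-1-yl]oxy}silane, via alkenyllithium 12 (not isolated), via alkenylzinc chloride 13 (not isolated)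
Conditions: 4 (2 equiv), t-BuLi (4 equiv), Et2O, −78 °C; ZnCl2 (2 equiv), THF, −78 °C → rt; then 11 (1 equiv), Ni(acac)2 (10 mol %), 2,2'-bipyridine (10 mol %), THF/DMF, rt
Reagents that add atoms: none
Why: Transmetalation of 13 to nickel gives a monovalent alkenylnickel–bipyridine complex that transfers one electron to the phthalimide ester 11; loss of phthalimide anion and CO2 leaves the primary C10' radical, which is captured by divalent alkenylnickel, and reductive elimination from the trivalent alkyl(alkenyl)nickel forms C10'–C11'. The closest known reaction type is the nickel-catalysed decarboxylative alkenylation of redox-active esters with alkenylzinc reagents, a radical sp3–sp2 cross-coupling. No ring is closed and no stereocentre is made. The step needs retention of the E geometry at C11'=C12', which is secured because the C–Li, C–Zn and C–Ni bonds at the sp2 carbon are configurationally stable and carry over the syn-addition of step 2. It also needs the E C7'=C8' alkene to survive next to a homoallylic radical: the only cyclisation in reach is a reversible 3-exo closure whose equilibrium lies far on the open side and which should be slower than capture by nickel, and since the carboxyl carbon is lost, the [3,3] shift of step 4 decides both the position of C10' and the geometry at C7'=C8'. Chemoselectivity rests on the redox-active ester being the only group that accepts an electron; the silyl ether and the remote isopropylidene alkene are spectators.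

Step 8
Reactants: 14 tert-butyldimethyl{[(3E,7E)-4,8,12-trimethyltrideca-3,7,11-trien-1-yl]oxy}silane
Product: 15 (3E,7E)-4,8,12-trimethyltrideca-3,7,11-trien-1-ol
Conditions: n-Bu4NF, THF, 0 °C → rt
Reagents that add atoms: none
Why: Fluoride cleaves the Si–O bond (desilylation driven by the strong Si–F bond) without affecting the three alkenes.

Step 9
Reactants: 15 (3E,7E)-4,8,12-trimethyltrideca-3,7,11-trien-1-ol
Product: 16 (3E,7E)-1-iodo-4,8,12-trimethyltrideca-3,7,11-triene
Conditions: I2, PPh3, imidazole, CH2Cl2, 0 °C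
Reagents that add atoms: iodine, II
Why: Appel-type iodination: the alkoxyphosphonium ion is displaced by iodide in an SN2 step at the primary carbon, so no alkene shifts.

Step 10
Reactants: 17 4-(tert-butyldimethylsilyloxy)but-2-yn-1-ol
Product: 19 (2Z)-4-(tert-butyldimethylsilyloxy)-3-iodobut-2-en-1-ol, via cyclic alkenylalanate 18 (not isolated)
Conditions: NaAlH2(OCH2CH2OCH3)2 (1.2 equiv), THF, 0 °C; then I2, THF, −78 → 0 °C
Reagents that add atoms: iodine, II
Why: Hydroxyl-directed trans-hydroalumination of the propargylic alcohol delivers hydride to C3' and aluminium to C4' inside a five-membered alanate, and iodinolysis with retention should give the Z iodoalkenol with iodine cis to the CH2OH group; the silyl ether side cannot direct.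

Step 11
Reactants: 19 (2Z)-4-(tert-butyldimethylsilyloxy)-3-iodobut-2-en-1-ol
Product: 20 {[(2Z)-4-bromo-2-iodobut-2-en-1-yl]oxy}(tert-butyl)dimethylsilane
Conditions: CBr4, PPh3, CH2Cl2, 0 °C
Reagents that add atoms: carbon tetrabromide, BrC(Br)(Br)Br
Why: Appel bromination converts the primary allylic alcohol to the bromide by SN2 displacement of the oxyphosphonium ion, leaving alkene geometry, vinyl iodide and silyl ether intact.

Step 12
Reactants: 21 2,2-dimethyl-1,3-dioxan-5-one; 22 (R)-1-amino-2-(methoxymethyl)pyrrolidine (RAMP)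
Product: 23 (R)-N-(2,2-dimethyl-1,3-dioxan-5-ylidene)-2-(methoxymethyl)pyrrolidin-1-amine
Conditions: benzene, reflux, water separator
Reagents that add atoms: none
Why: Condensation of the ketone with the N-amino group gives the hydrazone (hydrazone formation); the ketone is symmetrical, so no C=N isomers arise.

Step 13
Reactants: 23 (R)-N-(2,2-dimethyl-1,3-dioxan-5-ylidene)-2-(methoxymethyl)pyrrolidin-1-amine; 20 {[(2Z)-4-bromo-2-iodobut-2-en-1-yl]oxy}(tert-butyl)dimethylsilane
Product: 25 (R)-N-{(4R)-4-[(2Z)-4-(tert-butyldimethylsilyloxy)-3-iodobut-2-en-1-yl]-2,2-dimethyl-1,3-dioxan-5-ylidene}-2-(methoxymethyl)pyrrolidin-1-amine (C=N geometry left open), via lithium azaenolate 24 (not isolated)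
Conditions: 23 (1.3 equiv), t-BuLi (1.25 equiv), THF, −78 °C; then 20 (1.0 equiv), −100 °C → rt
Reagents that add atoms: none
Why: SAMP/RAMP-hydrazone alkylation: the lithium azaenolate, made rigid by chelation of lithium to the methoxymethyl arm, attacks the allylic bromide in an SN2 step on the face left open by the pyrrolidine ring, which with the R auxiliary should set the new centre (ring C4, the later C1') as R; the vinyl iodide is inert because no alkyllithium remains.

Step 14
Reactants: 25 (R)-N-{(4R)-4-[(2Z)-4-(tert-butyldimethylsilyloxy)-3-iodobut-2-en-1-yl]-2,2-dimethyl-1,3-dioxan-5-ylidene}-2-(methoxymethyl)pyrrolidin-1-amine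
Product: 26 (4R)-4-[(2Z)-4-(tert-butyldimethylsilyloxy)-3-iodobut-2-en-1-yl]-2,2-dimethyl-1,3-dioxan-5-one
Conditions: saturated aq. oxalic acid, Et2O, rt
Reagents that add atoms: water, O
Why: Two-phase acidic hydrolysis of the hydrazone returns the ketone and the auxiliary under conditions that should not enolise the C4 centre and leave acetonide, silyl ether and vinyl iodide in place.

Step 15
Reactants: 26 (4R)-4-[(2Z)-4-(tert-butyldimethylsilyloxy)-3-iodobut-2-en-1-yl]-2,2-dimethyl-1,3-dioxan-5-one
Product: 27 methyl (2E)-2-{(4R)-4-[(2Z)-4-(tert-butyldimethylsilyloxy)-3-iodobut-2-en-1-yl]-2,2-dimethyl-1,3-dioxan-5-ylidene}acetate (ester on the side of ring C6)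
Conditions: Ph3P=CHCO2CH3 (1.5 equiv), toluene, 50 °C
Reagents that add atoms: methyl (triphenylphosphoranylidene)acetate, COC(=O)C=P(c1ccccc1)(c1ccccc1)c1ccccc1
Why: Wittig olefination with a stabilised ylide under neutral conditions (no epimerisation at C4); allylic 1,3-strain with the C4 substituent should direct the ester to the side of the unsubstituted C6, which is the geometry needed for lactonisation onto O1.

Step 16
Reactants: 16 (3E,7E)-1-iodo-4,8,12-trimethyltrideca-3,7,11-triene; 27 methyl (2E)-2-{(4R)-4-[(2Z)-4-(tert-butyldimethylsilyloxy)-3-iodobut-2-en-1-yl]-2,2-dimethyl-1,3-dioxan-5-ylidene}acetate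
Product: 30 methyl (2E)-2-{(4R)-4-[(2E,6E,10E)-3-(tert-butyldimethylsilyloxymethyl)-7,11,15-trimethylhexadeca-2,6,10,14-tetraen-1-yl]-2,2-dimethyl-1,3-dioxan-5-ylidene}acetate, via alkyllithium 28 (not isolated), via alkylzinc bromide 29 (not isolated)
Conditions: 16 (1.3 equiv), t-BuLi (2.6 equiv), Et2O, −78 °C; ZnBr2 (1.4 equiv), THF, −78 → 0 °C; then 27 (1.0 equiv), PdCl2(dppf) (5 mol %; dppf = 1,1'-bis(diphenylphosphino)ferrocene), THF, rt → 40 °C
Reagents that add atoms: none
Why: Negishi coupling: iodine–lithium exchange and transmetalation give a primary homoallylic alkylzinc, and oxidative addition of the vinyl iodide to zerovalent palladium, transmetalation and reductive elimination form C4'–C5' with retention, so that the chain ends up cis to C2' and CH2OTBS trans to it, while ester, acetal and silyl ether are inert to the organozinc.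

Step 17
Reactants: 30 methyl (2E)-2-{(4R)-4-[(2E,6E,10E)-3-(tert-butyldimethylsilyloxymethyl)-7,11,15-trimethylhexadeca-2,6,10,14-tetraen-1-yl]-2,2-dimethyl-1,3-dioxan-5-ylidene}acetate
Product: 32 Hippolide C (4-[(1R,3E,7E,11E)-1-hydroxy-4-(hydroxymethyl)-8,12,16-trimethylheptadeca-3,7,11,15-tetraen-1-yl]furan-2(5H)-one), via triol ester 31 (not isolated)
Conditions: AcOH/THF/H2O (3:1:1), 45 °C
Reagents that add atoms: none
Why: Acid hydrolysis of the acetonide and the silyl ether frees the C5–OH, which lies cis to the ester and closes the butenolide ring by 5-exo-trig lactonisation with loss of methanol, while the C1' and C4'-CH2 hydroxyls stay free and C1' is not touched.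

**Compound list**

1 | 5-bromo-2-methylpent-2-ene | CC(C)=CCCBr | starting material
2 | 6-methylhept-5-en-1-yne | C#CCCC=C(C)C | intermediate
3 | [(1E)-2,6-dimethylhepta-1,5-dien-1-yl]dimethylalane | CC(C)=CCC/C(C)=C/[Al](C)C | intermediate
4 | (1E)-1-iodo-2,6-dimethylhepta-1,5-diene | CC(C)=CCC/C(C)=C/I | intermediate
5 | 3-(tert-butyldimethylsilyloxy)propanal | O=CCCO[Si](C)(C)C(C)(C)C | starting material
6 | 5-(tert-butyldimethylsilyloxy)-2-methylpent-1-en-3-ol (racemic) | C=C(C)C(O)CCO[Si](C)(C)C(C)(C)C | intermediate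
7 | mixed orthoester of 6 (1,1-diethoxyethyl ether) | CC(OCC)(OCC)OC(CCO[Si](C)(C)C(C)(C)C)C(C)=C | intermediate
8 | ketene acetal of 6 (1-ethoxyvinyl ether) | C=C(OCC)OC(CCO[Si](C)(C)C(C)(C)C)C(C)=C | intermediate
9 | ethyl (4E)-7-(tert-butyldimethylsilyloxy)-4-methylhept-4-enoate | CCOC(=O)CC/C(C)=C/CCO[Si](C)(C)C(C)(C)C | intermediate
10 | (4E)-7-(tert-butyldimethylsilyloxy)-4-methylhept-4-enoic acid | OC(=O)CC/C(C)=C/CCO[Si](C)(C)C(C)(C)C | intermediate
11 | 1,3-dioxoisoindolin-2-yl (4E)-7-(tert-butyldimethylsilyloxy)-4-methylhept-4-enoate | O=C(CC/C(C)=C/CCO[Si](C)(C)C(C)(C)C)ON1C(=O)c2ccccc2C1=O | intermediate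
12 | [(1E)-2,6-dimethylhepta-1,5-dien-1-yl]lithium | CC(C)=CCC/C(C)=C/[Li] | intermediate
13 | [(1E)-2,6-dimethylhepta-1,5-dien-1-yl]zinc chloride | CC(C)=CCC/C(C)=C/[Zn]Cl | intermediate
14 | tert-butyldimethyl{[(3E,7E)-4,8,12-trimethyltrideca-3,7,11-trien-1-yl]oxy}silane | CC(C)=CCC/C(C)=C/CC/C(C)=C/CCO[Si](C)(C)C(C)(C)C | intermediate
15 | (3E,7E)-4,8,12-trimethyltrideca-3,7,11-trien-1-ol | CC(C)=CCC/C(C)=C/CC/C(C)=C/CCO | intermediate
16 | (3E,7E)-1-iodo-4,8,12-trimethyltrideca-3,7,11-triene | CC(C)=CCC/C(C)=C/CC/C(C)=C/CCI | intermediate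
17 | 4-(tert-butyldimethylsilyloxy)but-2-yn-1-ol | OCC#CCO[Si](C)(C)C(C)(C)C | starting material
18 | sodium cyclic alkenylalanate (1-oxa-2-aluminacyclopent-3-ene with two 2-methoxyethoxy groups on Al and CH2OTBS on C3) | [Na+].COCCO[Al-]1(OCCOC)OCC=C1CO[Si](C)(C)C(C)(C)C | intermediate
19 | (2Z)-4-(tert-butyldimethylsilyloxy)-3-iodobut-2-en-1-ol | OC/C=C(\I)CO[Si](C)(C)C(C)(C)C | intermediate
20 | {[(2Z)-4-bromo-2-iodobut-2-en-1-yl]oxy}(tert-butyl)dimethylsilane | BrC/C=C(\I)CO[Si](C)(C)C(C)(C)C | intermediate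
21 | 2,2-dimethyl-1,3-dioxan-5-one | CC1(C)OCC(=O)CO1 | starting material
22 | (R)-1-amino-2-(methoxymethyl)pyrrolidine (RAMP) | COC[C@H]1CCCN1N | starting material
23 | (R)-N-(2,2-dimethyl-1,3-dioxan-5-ylidene)-2-(methoxymethyl)pyrrolidin-1-amine | COC[C@H]1CCCN1N=C1COC(C)(C)OC1 | intermediate
24 | lithium azaenolate of 23 | COC[C@H]1CCCN1N([Li])C1=COC(C)(C)OC1 | intermediate
25 | (R)-N-{(4R)-4-[(2Z)-4-(tert-butyldimethylsilyloxy)-3-iodobut-2-en-1-yl]-2,2-dimethyl-1,3-dioxan-5-ylidene}-2-(methoxymethyl)pyrrolidin-1-amine | COC[C@H]1CCCN1N=C1COC(C)(C)O[C@@H]1C/C=C(\I)CO[Si](C)(C)C(C)(C)C | intermediate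
26 | (4R)-4-[(2Z)-4-(tert-butyldimethylsilyloxy)-3-iodobut-2-en-1-yl]-2,2-dimethyl-1,3-dioxan-5-one | O=C1COC(C)(C)O[C@@H]1C/C=C(\I)CO[Si](C)(C)C(C)(C)C | intermediate
27 | methyl (2E)-2-{(4R)-4-[(2Z)-4-(tert-butyldimethylsilyloxy)-3-iodobut-2-en-1-yl]-2,2-dimethyl-1,3-dioxan-5-ylidene}acetate | COC(=O)/C=C1\COC(C)(C)O[C@@H]1C/C=C(\I)CO[Si](C)(C)C(C)(C)C | intermediate
28 | [(3E,7E)-4,8,12-trimethyltrideca-3,7,11-trien-1-yl]lithium | CC(C)=CCC/C(C)=C/CC/C(C)=C/CC[Li] | intermediate
29 | [(3E,7E)-4,8,12-trimethyltrideca-3,7,11-trien-1-yl]zinc bromide | CC(C)=CCC/C(C)=C/CC/C(C)=C/CC[Zn]Br | intermediate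
30 | methyl (2E)-2-{(4R)-4-[(2E,6E,10E)-3-(tert-butyldimethylsilyloxymethyl)-7,11,15-trimethylhexadeca-2,6,10,14-tetraen-1-yl]-2,2-dimethyl-1,3-dioxan-5-ylidene}acetate | COC(=O)/C=C1\COC(C)(C)O[C@@H]1C/C=C(\CC/C=C(\C)CC/C=C(\C)CCC=C(C)C)CO[Si](C)(C)C(C)(C)C | intermediate
31 | methyl (2E)-4-hydroxy-3-[(1R,3E,7E,11E)-1-hydroxy-4-(hydroxymethyl)-8,12,16-trimethylheptadeca-3,7,11,15-tetraen-1-yl]but-2-enoate (ester cis to CH2OH) | COC(=O)/C=C(\CO)[C@H](O)C/C=C(\CC/C=C(\C)CC/C=C(\C)CCC=C(C)C)CO | intermediate
32 | Hippolide C, 4-[(1R,3E,7E,11E)-1-hydroxy-4-(hydroxymethyl)-8,12,16-trimethylheptadeca-3,7,11,15-tetraen-1-yl]furan-2(5H)-one | CC(C)=CCC/C(C)=C/CC/C(C)=C/CC/C(=C\C[C@@H](O)C1=CC(=O)OC1)CO | target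

**Count**

Total step count: 17. Longest linear sequence: 9 steps (3, 4, 5, 6, 7, 8, 9, 16, 17).

**Steps most likely to fail**

1. Step 7. What may go wrong: erosion of the E geometry at C7'=C8' through reversible cyclopropylcarbinyl closure of the C10' radical, or loss of the alkenyl partner by homocoupling or protonation before it is transferred. The fallback sets out from aldehyde 5 and iodide 4 and comes back at 14, forming the same bond by a two-electron path. Wittig olefination of 5 with 2-(triphenylphosphoranylidene)propanal (toluene, 80 °C) should give (2E)-5-(tert-butyldimethylsilyloxy)-2-methylpent-2-enal F1. Methylenation with Ph3P=CH2 (THF, 0 °C) gives the diene tert-butyl{[(3E)-4-methylhexa-3,5-dien-1-yl]oxy}dimethylsilane F2. 9-Borabicyclo[3.3.1]nonane (THF, rt) should hydroborate only the monosubstituted vinyl group, at its terminal carbon C10', to give the B-alkyl-9-borabicyclo[3.3.1]nonane F3. B-alkyl Suzuki–Miyaura coupling of F3 with 4 (PdCl2(dppf), AsPh3, Cs2CO3, DMF/H2O, rt) then gives 14 without a free radical.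

2. Step 15. What may go wrong: poor geometric control in the olefination (ester turned towards C4), which would lead to the regioisomeric lactone in step 17, or enolisation of the C4 centre on heating with the ylide. The fallback sets out from ketone 26 and comes back at target 32; it fixes the lactone regiochemistry by which hydroxyl is acylated, not by alkene geometry. Methanolysis of the acetonide only (PPTS, MeOH, rt) gives (3R,5Z)-7-(tert-butyldimethylsilyloxy)-1,3-dihydroxy-6-iodohept-5-en-2-one F4. Ketenylidenetriphenylphosphorane (Ph3P=C=C=O, toluene, 60 °C) acylates the primary hydroxyl, and the ylide so formed closes onto the ketone by intramolecular Wittig reaction to give 4-[(1R,3Z)-5-(tert-butyldimethylsilyloxy)-1-hydroxy-4-iodopent-3-en-1-yl]furan-2(5H)-one F5. Negishi coupling of F5 with 29 (2.5 equiv, one equivalent allowed for the free hydroxyl; PdCl2(dppf), THF, rt) gives Hippolide C mono-tert-butyldimethylsilyl ether F6. AcOH/THF/H2O (3:1:1, rt) then gives 32.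

3. Step 16. What may go wrong: slow oxidative addition and transmetalation at the fully substituted iodoalkene carbon of the functionalised partner, with competing β-hydride elimination or protonation of the alkylzinc. The fallback sets out from iodide 16 and iodo alcohol 19 and comes back at 30; it moves the sp2–sp3 union ahead of the auxiliary chemistry and uses boron instead of zinc. Iodine–lithium exchange on 16 (t-BuLi, Et2O, −78 °C) gives 28, which is trapped with 9-methoxy-9-borabicyclo[3.3.1]nonane as the lithium B-alkyl-B-methoxy borinate F7. Suzuki–Miyaura coupling with 19 (PdCl2(dppf), AsPh3, K3PO4 aq., DMF, rt) gives (2E,6E,10E)-3-(tert-butyldimethylsilyloxymethyl)-7,11,15-trimethylhexadeca-2,6,10,14-tetraen-1-ol F8. Appel bromination (CBr4, PPh3, CH2Cl2, 0 °C) gives the allylic bromide F9. Alkylation of azaenolate 24 with F9 as in step 13 gives the alkylated hydrazone F10. Oxalic acid hydrolysis as in step 14 gives the ketone (4R)-4-[(2E,6E,10E)-3-(tert-butyldimethylsilyloxymethyl)-7,11,15-trimethylhexadeca-2,6,10,14-tetraen-1-yl]-2,2-dimethyl-1,3-dioxan-5-one F11. Wittig olefination as in step 15 gives 30.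

**Further compounds**

F1 | step 7 | (2E)-5-(tert-butyldimethylsilyloxy)-2-methylpent-2-enal | O=C/C(C)=C/CCO[Si](C)(C)C(C)(C)C
F2 | step 7 | tert-butyl{[(3E)-4-methylhexa-3,5-dien-1-yl]oxy}dimethylsilane | C=C/C(C)=C/CCO[Si](C)(C)C(C)(C)C
F3 | step 7 | 9-[(3E)-6-(tert-butyldimethylsilyloxy)-3-methylhex-3-en-1-yl]-9-borabicyclo[3.3.1]nonane | CC(C)(C)[Si](C)(C)OCC/C=C(\C)CCB1C2CCCC1CCC2
F4 | step 15 | (3R,5Z)-7-(tert-butyldimethylsilyloxy)-1,3-dihydroxy-6-iodohept-5-en-2-one | OCC(=O)[C@H](O)C/C=C(\I)CO[Si](C)(C)C(C)(C)C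
F5 | step 15 | 4-[(1R,3Z)-5-(tert-butyldimethylsilyloxy)-1-hydroxy-4-iodopent-3-en-1-yl]furan-2(5H)-one | O=C1C=C(CO1)[C@H](O)C/C=C(\I)CO[Si](C)(C)C(C)(C)C
F6 | step 15 | Hippolide C mono-tert-butyldimethylsilyl ether (silyl on the C4'-CH2 oxygen) | CC(C)=CCC/C(C)=C/CC/C(C)=C/CC/C(=C\C[C@@H](O)C1=CC(=O)OC1)CO[Si](C)(C)C(C)(C)C
F7 | step 16 | lithium 9-methoxy-9-[(3E,7E)-4,8,12-trimethyltrideca-3,7,11-trien-1-yl]-9-boratabicyclo[3.3.1]nonane | [Li+].CO[B-]1(CC/C=C(\C)CC/C=C(\C)CCC=C(C)C)C2CCCC1CCC2
F8 | step 16 | (2E,6E,10E)-3-(tert-butyldimethylsilyloxymethyl)-7,11,15-trimethylhexadeca-2,6,10,14-tetraen-1-ol | OC/C=C(\CC/C=C(\C)CC/C=C(\C)CCC=C(C)C)CO[Si](C)(C)C(C)(C)C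
F9 | step 16 | {[(2E,6E,10E)-2-(2-bromoethylidene)-6,10,14-trimethylpentadeca-5,9,13-trien-1-yl]oxy}(tert-butyl)dimethylsilane | BrC/C=C(\CC/C=C(\C)CC/C=C(\C)CCC=C(C)C)CO[Si](C)(C)C(C)(C)C
F10 | step 16 | (R)-N-{(4R)-4-[(2E,6E,10E)-3-(tert-butyldimethylsilyloxymethyl)-7,11,15-trimethylhexadeca-2,6,10,14-tetraen-1-yl]-2,2-dimethyl-1,3-dioxan-5-ylidene}-2-(methoxymethyl)pyrrolidin-1-amine | COC[C@H]1CCCN1N=C1COC(C)(C)O[C@@H]1C/C=C(\CC/C=C(\C)CC/C=C(\C)CCC=C(C)C)CO[Si](C)(C)C(C)(C)C
F11 | step 16 | (4R)-4-[(2E,6E,10E)-3-(tert-butyldimethylsilyloxymethyl)-7,11,15-trimethylhexadeca-2,6,10,14-tetraen-1-yl]-2,2-dimethyl-1,3-dioxan-5-one | O=C1COC(C)(C)O[C@@H]1C/C=C(\CC/C=C(\C)CC/C=C(\C)CCC=C(C)C)CO[Si](C)(C)C(C)(C)C
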